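## Retrosynthetic overview

1. The ten-membered ring is closed last, at C4–C5, by nickel-catalysed electroreductive coupling of the two alkenyl iodides of seco-diiodide 35.
2. 35 comes from a three-component union of enone 7, Me2CuLi and aldehyde 19, which sets the C1 quaternary centre and the C9–C10 bond.
3. Enone 7 comes from (−)-quinic acid (C13, C14). C11 becomes the epoxide via methylenation and epoxidation. The C2 arm is built from a silylmethyl group via a (Z)-β-iodo enone and substrate-controlled reduction.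
4. Aldehyde 19 comes from dimethyl (R)-malate (C8): Fráter–Seebach methylation (C17), Seebach dioxolanone alkylation (C9), chelation-controlled alkynylation and lactonisation (C7).
5. Ring order: cyclohexane (bought), γ-lactone, spiro-epoxide, ten-membered ring.

Assumption: briarane numbering of the target is used for every intermediate (C15 = methyl on C1, C16 = CH2OH on C5, C18 = methyl on C17, C19 = lactone C=O, C20 = epoxide CH2). "Seco" means the C4–C5 bond is absent. Stereocentres present in an intermediate have the configuration they have in 36 unless stated.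

## Route

Step 1
Reactants: 1 (−)-quinic acid
Product: 2 3,4-O-isopropylidene-quinic acid 1,5-lactone
Conditions: Me2C(OMe)2, TsOH·H2O (cat.), acetone, reflux
Reagents that add atoms: 2,2-dimethoxypropane, COC(C)(C)OC
Why: Acid-catalysed acetalisation of the cis-3,4-diol with lactonisation of the carboxyl group onto the cis 5-hydroxyl, no stereocentre being touched.

Step 2
Reactants: 2 3,4-O-isopropylidene-quinic acid 1,5-lactone
Product: 4 (3R,4S,5R)-3-hydroxy-4,5-(isopropylidenedioxy)cyclohexanone, via triol 3 (not isolated)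
Conditions: NaBH4, EtOH, 0 °C to rt; then NaIO4, aq. phosphate buffer (pH 7), 0 °C
Reagents that add atoms: none
Why: Hydride reduction of the lactone and Malaprade (periodate) cleavage of the tertiary/primary 1,2-diol give the ketone (future C11) with loss of the former carboxyl carbon.

Step 3
Reactants: 4 (3R,4S,5R)-3-hydroxy-4,5-(isopropylidenedioxy)cyclohexanone
Product: 5 (4S,5R)-4,5-(isopropylidenedioxy)cyclohex-2-en-1-one
Conditions: MsCl, Et3N, CH2Cl2, 0 °C to rt
Reagents that add atoms: none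
Why: Mesylation of the β-hydroxyl and E1cB elimination give the conjugated enone, leaving the acetonide centres (future C13, C14) untouched.

Step 4
Reactants: 5 (4S,5R)-4,5-(isopropylidenedioxy)cyclohex-2-en-1-one
Product: 7 (4S,5R)-3-{[(isopropoxy)dimethylsilyl]methyl}-4,5-(isopropylidenedioxy)cyclohex-2-en-1-one, via silyl enol ether 6 (not isolated)
Conditions: (iPrO)Me2SiCH2MgCl (from (iPrO)Me2SiCH2Cl, Mg), CuI (10 mol %), Me3SiCl, THF, −78 °C; then Pd(OAc)2 (10 mol %), O2 (1 atm), DMSO, rt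
Reagents that add atoms: [(isopropoxydimethylsilyl)methyl]magnesium chloride, CC(C)O[Si](C)(C)C[Mg]Cl
Why: Copper-catalysed conjugate addition of the Tamao hydroxymethyl-anion equivalent is trapped as the silyl enol ether, and Larock–Saegusa dehydrogenation restores the enone regiospecifically with the C2 carbon now on the β-carbon (the transient stereocentre is erased).

Step 5
Reactants: 8 dimethyl (R)-malate
Product: 9 dimethyl (2R,3S)-2-hydroxy-3-methylbutanedioate
Conditions: LiN(iPr)2 (2.2 equiv), THF, −78 to −20 °C; MeI, −78 °C to rt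
Reagents that add atoms: iodomethane, CI
Why: Fráter–Seebach alkylation: the chelated alkoxide–enolate dianion is methylated anti to the alkoxide, setting C17 (anti, about 9:1) under control of the bought C8 centre.

Step 6
Reactants: 9 dimethyl (2R,3S)-2-hydroxy-3-methylbutanedioate
Product: 10 (2R,3S)-2-hydroxy-3-methylbutanedioic acid
Conditions: KOH, MeOH/H2O, 0 °C to rt; then aq. HCl
Reagents that add atoms: potassium hydroxide, [K+].[OH-]
Why: Saponification of both esters frees the α-hydroxy acid for acetalisation without touching either stereocentre.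

Step 7
Reactants: 10 (2R,3S)-2-hydroxy-3-methylbutanedioic acid
Product: 11 (2S)-2-[(2R,4R)-2-tert-butyl-5-oxo-1,3-dioxolan-4-yl]propanoic acid (tert-butyl and side chain cis)
Conditions: tBuCHO, TsOH·H2O (cat.), H2SO4 (cat.), pentane, reflux (water separator)
Reagents that add atoms: pivalaldehyde, CC(C)(C)C=O
Why: Seebach acetalisation (self-regeneration of stereocentres) gives the thermodynamically preferred cis-dioxolanone, which stores the C8 configuration in the acetal centre.

Step 8
Reactants: 11 (2S)-2-[(2R,4R)-2-tert-butyl-5-oxo-1,3-dioxolan-4-yl]propanoic acid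
Product: 12 (2S)-2-[(2R,4R)-2-tert-butyl-5-oxo-4-(phenylsulfanylmethyl)-1,3-dioxolan-4-yl]propanoic acid (CH2SPh trans to tert-butyl)
Conditions: LiN(SiMe3)2 (2.2 equiv), THF, −78 °C; PhSCH2Cl, −78 to −20 °C; then aq. HCl
Reagents that add atoms: chloromethyl phenyl sulfide, ClCSc1ccccc1
Why: Seebach alkylation of the carboxylate–enolate dianion: the electrophile enters trans to the tert-butyl group, so C8 becomes quaternary with overall retention and carries C9.

Step 9
Reactants: 12 (2S)-2-[(2R,4R)-2-tert-butyl-5-oxo-4-(phenylsulfanylmethyl)-1,3-dioxolan-4-yl]propanoic acid; 13 tert-butyl(diphenyl)(prop-2-yn-1-yloxy)silane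
Product: 16 hydroxy lactone (C19/C7 γ-lactone with 17-methyl, 8-OH, 8-CH2SPh and 7-[3-(tert-butyldiphenylsilyloxy)prop-1-ynyl]), via lactol 14 (not isolated), via dihydroxy acid 15 (not isolated)
Conditions: iBu2AlH (2.2 equiv), CH2Cl2, −78 °C; then BrMgC≡CCH2OSiPh2tBu (from 13, EtMgBr; 3.5 equiv), THF, −78 to 0 °C; then aq. HCl; TsOH (cat.), CH2Cl2, rt
Reagents that add atoms: none
Why: Half-reduction of the activated dioxolanone to the lactol, Cram-chelate addition of the alkynyl Grignard reagent to the liberated α-oxy aldehyde from the side of the smaller CH2SPh group (sets C7), then acid-induced loss of pivalaldehyde and γ-lactonisation onto the C19 acid.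

Step 10
Reactants: 16 hydroxy lactone
Product: 17 8-O-triethylsilyl lactone
Conditions: Et3SiOTf, 2,6-lutidine, CH2Cl2, −78 to 0 °C
Reagents that add atoms: triethylsilyl trifluoromethanesulfonate, CC[Si](CC)(CC)OS(=O)(=O)C(F)(F)F
Why: Silylation of the tertiary C8 hydroxyl with the silyl triflate masks the only acidic proton before enolate chemistry.

Step 11
Reactants: 17 8-O-triethylsilyl lactone
Product: 19 lactone aldehyde (C9 aldehyde on C8), via chloro sulfide 18 (not isolated)
Conditions: N-chlorosuccinimide, CCl4, 0 °C to rt; then AgNO3, 2,6-lutidine, MeCN/H2O, 0 °C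
Reagents that add atoms: water, O
Why: Pummerer-type α-chlorination of the sulfide and silver-assisted hydrolysis of the α-chloro sulfide unmask the non-enolisable C9 aldehyde.

Step 12
Reactants: 7 (4S,5R)-3-{[(isopropoxy)dimethylsilyl]methyl}-4,5-(isopropylidenedioxy)cyclohex-2-en-1-one; 19 lactone aldehyde
Product: 22 seco aldol acetate (11-oxo, 9-OAc, 8-OSiEt3, 13,14-O-isopropylidene, C2 as CH2SiMe2(OiPr), 5,6-alkyne, 16-OSiPh2tBu), via lithium enolate 20 (not isolated), via lithium aldolate 21 (not isolated)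
Conditions: Me2CuLi (from MeLi, CuI; 1.05 equiv), Et2O, −78 to −30 °C; then 19, THF, −78 °C; then Ac2O, DMAP, −78 to 0 °C
Reagents that add atoms: lithium dimethylcuprate, [Li+].C[Cu-]C; acetic anhydride, CC(=O)OC(C)=O
Why: Conjugate addition of methyl anti to the C14 acetonide oxygen sets the C1 quaternary centre, the enolate adds to 19 through a Zimmerman–Traxler chair (anti aldol) on the face trans to the bulkier C1 arm so that C9 and C10 arise trans-diequatorial, and acetylation of the aldolate blocks the retro-aldol reaction.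

Step 13
Reactants: 22 seco aldol acetate
Product: 23 seco 11(20)-methylene compound
Conditions: Zn, CH2Br2, TiCl4, THF/CH2Cl2, 0 °C to rt
Reagents that add atoms: dibromomethane, BrCBr
Why: Takai–Lombardo methylenation converts the hindered, base-sensitive β-acetoxy ketone into the exocyclic alkene under non-basic conditions without touching the ester carbonyls.

Step 14
Reactants: 23 seco 11(20)-methylene compound
Product: 24 seco C2 primary alcohol
Conditions: H2O2 (30 %), KF, KHCO3, THF/MeOH, rt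
Reagents that add atoms: hydrogen peroxide, OO
Why: Tamao–Kumada oxidation replaces the carbon–silicon bond of the alkoxysilane by a carbon–oxygen bond.

Step 15
Reactants: 24 seco C2 primary alcohol
Product: 25 seco C2 aldehyde
Conditions: Dess–Martin periodinane, CH2Cl2, rt
Reagents that add atoms: none
Why: Dess–Martin oxidation gives the neopentyl aldehyde, which cannot epimerise because C1 is quaternary.

Step 16
Reactants: 25 seco C2 aldehyde
Product: 26 seco propargylic alcohols (both C2 epimers)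
Conditions: HC≡CMgBr, THF, −78 to −40 °C; then aq. NH4Cl
Reagents that add atoms: ethynylmagnesium bromide, C#C[Mg]Br
Why: Grignard addition to the aldehyde at low temperature leaves esters and lactone untouched; the C2 configuration is not controlled here and is erased in the next step.

Step 17
Reactants: 26 seco propargylic alcohols
Product: 27 seco ynone (C2 ketone, C3≡C4)
Conditions: Dess–Martin periodinane, CH2Cl2, rt
Reagents that add atoms: none
Why: Dess–Martin oxidation converges both epimers to the terminal ynone.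

Step 18
Reactants: 27 seco ynone
Product: 28 seco (Z)-β-iodo enone
Conditions: NaI, AcOH, rt
Reagents that add atoms: sodium iodide, [Na+].[I-]
Why: Conjugate addition of iodide to the ynone and anti protonation (hydroiodination) give the (Z)-β-iodo enone kinetically.

Step 19
Reactants: 28 seco (Z)-β-iodo enone
Product: 29 seco (2S)-(Z)-iodoallylic alcohol
Conditions: Zn(BH4)2, Et2O, −40 °C; then aq. NH4Cl
Reagents that add atoms: none
Why: 1,2-Reduction in which zinc chelates the C2 carbonyl and the C14 oxygen delivers hydride anti to the axial C10 branch of the chelate, the same face the Felkin–Anh model predicts, giving the 2S alcohol syn to the C14 oxygen.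

Step 20
Reactants: 29 seco (2S)-(Z)-iodoallylic alcohol
Product: 30 seco tetraol (2-, 8-, 13-, 14-OH; 9-OAc)
Conditions: AcOH/H2O/THF (3:1:1), 50 °C
Reagents that add atoms: none
Why: Mild acid hydrolysis removes the isopropylidene acetal and the triethylsilyl ether while the tert-butyldiphenylsilyl ether, the esters and the alkenyl iodide survive.

Step 21
Reactants: 30 seco tetraol
Product: 31 seco tetraacetate (2-, 9-, 13-, 14-OAc; 8-OH)
Conditions: Ac2O, pyridine, DMAP (cat.), CH2Cl2, 0 °C to rt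
Reagents that add atoms: acetic anhydride, CC(=O)OC(C)=O
Why: DMAP-catalysed acetylation esterifies the three secondary hydroxyls and leaves the hindered tertiary C8 hydroxyl free.

Step 22
Reactants: 31 seco tetraacetate
Product: 32 seco 11,20-epoxide
Conditions: mCPBA, NaHCO3, CH2Cl2, 0 °C
Reagents that add atoms: 3-chloroperoxybenzoic acid, OOC(=O)c1cccc(Cl)c1
Why: Prilezhaev epoxidation of the only electron-rich alkene from the face opposite the axial C15 methyl group gives the 11S spiro-epoxide (oxygen equatorial); the alkenyl iodide and the alkyne are too electron-poor to react.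

Step 23
Reactants: 32 seco 11,20-epoxide
Product: 33 seco propargylic alcohol (16-OH)
Conditions: Bu4NF, AcOH (1:1), THF, 0 °C to rt
Reagents that add atoms: none
Why: Buffered fluoride cleaves the primary silyl ether without acetate migration or epoxide opening.

Step 24
Reactants: 33 seco propargylic alcohol
Product: 35 seco diiodide (C4 and C5 alkenyl iodides), via alkenylstannane 34 (not isolated)
Conditions: [Cp*RuCl]4 (2.5 mol %), Bu3SnH, CH2Cl2, rt; then I2, CH2Cl2, 0 °C
Reagents that add atoms: iodine, [I][I]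
Why: Hydroxyl-directed ruthenium-catalysed trans-hydrostannation puts tin on C5 (proximal to the C16 hydroxyl) with hydrogen anti, and iododestannylation proceeds with retention, so iodine is cis to C7.

Step 25
Reactants: 35 seco diiodide
Product: 36 target (CNP0317528.3)
Conditions: NiBr2(MeOCH2CH2OMe) (20 mol %), 4,4'-di-tert-butyl-2,2'-bipyridine (24 mol %), Bu4NBr, DMA, undivided cell, Zn anode, Ni-foam cathode, constant current 2 mA, 35 added over 10 h (final 1 mM), rt
Reagents that add atoms: none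
Why: Proposed new method: nickel-catalysed electroreductive intramolecular alkenyl–alkenyl cross-electrophile coupling closes the ten-membered ring at C4–C5, in that cathodically generated zerovalent nickel inserts into the less hindered (Z)-C4–iodine bond, the alkenylnickel is reduced at the cathode to the monovalent stage and inserts intramolecularly into the C5–iodine bond, and the trivalent dialkenylnickel reductively eliminates the (3Z,5E)-diene with retention at both alkenes and without touching any stereocentre; the closest known reaction type is the NiBr2(bipyridine)-catalysed electroreductive coupling of alkenyl halides to 1,3-dienes with a sacrificial anode, so far only intermolecular.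

## Compound list

1 | (−)-quinic acid, (1S,3R,4S,5R)-1,3,4,5-tetrahydroxycyclohexanecarboxylic acid | OC(=O)[C@]1(O)C[C@@H](O)[C@@H](O)[C@H](O)C1 | starting material
2 | 3,4-O-isopropylidene-quinic acid 1,5-lactone | O=C1[C@]2(O)C[C@H]3OC(C)(C)O[C@H]3[C@H](O1)C2 | intermediate
3 | triol: 1-(hydroxymethyl)-3,4-O-isopropylidene-cyclohexane-1,3,4,5-tetrol (from lactone reduction) | OC[C@]1(O)C[C@H]2OC(C)(C)O[C@H]2[C@H](O)C1 | intermediate
4 | (3R,4S,5R)-3-hydroxy-4,5-(isopropylidenedioxy)cyclohexanone | O=C1C[C@H]2OC(C)(C)O[C@H]2[C@H](O)C1 | intermediate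
5 | (4S,5R)-4,5-(isopropylidenedioxy)cyclohex-2-en-1-one | O=C1C[C@H]2OC(C)(C)O[C@H]2C=C1 | intermediate
6 | trimethylsilyl enol ether of the 3-(silylmethyl) conjugate adduct (silylmethyl trans to the acetonide) | C[Si](C)(C)OC1=C[C@@H](C[Si](C)(C)OC(C)C)[C@@H]2OC(C)(C)O[C@@H]2C1 | intermediate
7 | (4S,5R)-3-{[(isopropoxy)dimethylsilyl]methyl}-4,5-(isopropylidenedioxy)cyclohex-2-en-1-one | O=C1C[C@H]2OC(C)(C)O[C@H]2C(C[Si](C)(C)OC(C)C)=C1 | intermediate
8 | dimethyl (R)-malate | COC(=O)C[C@@H](O)C(=O)OC | starting material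
9 | dimethyl (2R,3S)-2-hydroxy-3-methylbutanedioate | COC(=O)[C@@H](C)[C@@H](O)C(=O)OC | intermediate
10 | (2R,3S)-2-hydroxy-3-methylbutanedioic acid | OC(=O)[C@@H](C)[C@@H](O)C(O)=O | intermediate
11 | (2S)-2-[(2R,4R)-2-tert-butyl-5-oxo-1,3-dioxolan-4-yl]propanoic acid (cis) | OC(=O)[C@@H](C)[C@H]1O[C@@H](C(C)(C)C)OC1=O | intermediate
12 | (2S)-2-[(2R,4R)-2-tert-butyl-5-oxo-4-(phenylsulfanylmethyl)-1,3-dioxolan-4-yl]propanoic acid (CH2SPh trans to tert-butyl) | OC(=O)[C@@H](C)[C@@]1(CSc2ccccc2)O[C@@H](C(C)(C)C)OC1=O | intermediate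
13 | tert-butyl(diphenyl)(prop-2-yn-1-yloxy)silane | C#CCO[Si](c1ccccc1)(c1ccccc1)C(C)(C)C | starting material
14 | lactol: 12 with the ring C=O reduced to CH–OH (either epimer) | OC(=O)[C@@H](C)[C@@]1(CSc2ccccc2)O[C@@H](C(C)(C)C)OC1O | intermediate
15 | dihydroxy acid: 2-methyl-3-hydroxy-3-(phenylsulfanylmethyl)-4-hydroxy-7-(tert-butyldiphenylsilyloxy)hept-5-ynoic acid (C17, C8, C7 as in 36) | CC(C)(C)[Si](c1ccccc1)(c1ccccc1)OCC#C[C@@H](O)[C@@](O)(CSc1ccccc1)[C@H](C)C(O)=O | intermediate
16 | hydroxy lactone: γ-lactone C19(=O)–C17H(Me)–C8(OH)(CH2SPh)–C7H(C≡C–CH2OSiPh2tBu)–O | CC(C)(C)[Si](c1ccccc1)(c1ccccc1)OCC#C[C@H]2OC(=O)[C@@H](C)[C@]2(O)CSc1ccccc1 | intermediate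
17 | 8-O-triethylsilyl ether of 16 | CC(C)(C)[Si](c1ccccc1)(c1ccccc1)OCC#C[C@H]2OC(=O)[C@@H](C)[C@]2(O[Si](CC)(CC)CC)CSc1ccccc1 | intermediate
18 | α-chloro sulfide of 17 (C9 as CHCl–SPh, either epimer) | CC(C)(C)[Si](c1ccccc1)(c1ccccc1)OCC#C[C@H]2OC(=O)[C@@H](C)[C@]2(O[Si](CC)(CC)CC)C(Cl)Sc1ccccc1 | intermediate
19 | lactone aldehyde: as 17 with C9 as CHO | CC(C)(C)[Si](c1ccccc1)(c1ccccc1)OCC#C[C@H]2OC(=O)[C@@H](C)[C@]2(O[Si](CC)(CC)CC)C=O | intermediate
20 | lithium enolate (C10=C11–OLi) of the 3-methyl-3-(silylmethyl) ketone; C1 methyl trans to the acetonide | [Li]OC1=C[C@](C)(C[Si](C)(C)OC(C)C)[C@@H]2OC(C)(C)O[C@@H]2C1 | intermediate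
21 | lithium aldolate: 22 with C9–OLi instead of C9–OAc | CC(C)(C)[Si](c1ccccc1)(c1ccccc1)OCC#C[C@H]2OC(=O)[C@@H](C)[C@]2(O[Si](CC)(CC)CC)[C@@H](O[Li])[C@@H]3C(=O)C[C@H]4OC(C)(C)O[C@H]4[C@]3(C[Si](C)(C)OC(C)C)C | intermediate
22 | seco aldol acetate: 11-oxo, 9-OAc, 8-OSiEt3, 13,14-O-isopropylidene, C2 as CH2SiMe2(OiPr), C5≡C6, 16-OSiPh2tBu, C19/C7 lactone | CC(C)(C)[Si](c1ccccc1)(c1ccccc1)OCC#C[C@H]2OC(=O)[C@@H](C)[C@]2(O[Si](CC)(CC)CC)[C@@H](OC(C)=O)[C@@H]3C(=O)C[C@H]4OC(C)(C)O[C@H]4[C@]3(C[Si](C)(C)OC(C)C)C | intermediate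
23 | seco 11(20)-methylene compound: 22 with C11=CH2 | CC(C)(C)[Si](c1ccccc1)(c1ccccc1)OCC#C[C@H]2OC(=O)[C@@H](C)[C@]2(O[Si](CC)(CC)CC)[C@@H](OC(C)=O)[C@@H]3C(=C)C[C@H]4OC(C)(C)O[C@H]4[C@]3(C[Si](C)(C)OC(C)C)C | intermediate
24 | seco C2 primary alcohol: 23 with C2 as CH2OH | CC(C)(C)[Si](c1ccccc1)(c1ccccc1)OCC#C[C@H]2OC(=O)[C@@H](C)[C@]2(O[Si](CC)(CC)CC)[C@@H](OC(C)=O)[C@@H]3C(=C)C[C@H]4OC(C)(C)O[C@H]4[C@]3(CO)C | intermediate
25 | seco C2 aldehyde | CC(C)(C)[Si](c1ccccc1)(c1ccccc1)OCC#C[C@H]2OC(=O)[C@@H](C)[C@]2(O[Si](CC)(CC)CC)[C@@H](OC(C)=O)[C@@H]3C(=C)C[C@H]4OC(C)(C)O[C@H]4[C@]3(C=O)C | intermediate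
26 | seco propargylic alcohols: C2H(OH)–C≡CH, both C2 epimers | CC(C)(C)[Si](c1ccccc1)(c1ccccc1)OCC#C[C@H]2OC(=O)[C@@H](C)[C@]2(O[Si](CC)(CC)CC)[C@@H](OC(C)=O)[C@@H]3C(=C)C[C@H]4OC(C)(C)O[C@H]4[C@]3(C(O)C#C)C | intermediate
27 | seco ynone: C2(=O)–C≡CH | CC(C)(C)[Si](c1ccccc1)(c1ccccc1)OCC#C[C@H]2OC(=O)[C@@H](C)[C@]2(O[Si](CC)(CC)CC)[C@@H](OC(C)=O)[C@@H]3C(=C)C[C@H]4OC(C)(C)O[C@H]4[C@]3(C(=O)C#C)C | intermediate
28 | seco (Z)-β-iodo enone: C2(=O)–CH=CH–I (Z) | CC(C)(C)[Si](c1ccccc1)(c1ccccc1)OCC#C[C@H]2OC(=O)[C@@H](C)[C@]2(O[Si](CC)(CC)CC)[C@@H](OC(C)=O)[C@@H]3C(=C)C[C@H]4OC(C)(C)O[C@H]4[C@]3(C(=O)/C=C\I)C | intermediate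
29 | seco (2S)-(Z)-iodoallylic alcohol | CC(C)(C)[Si](c1ccccc1)(c1ccccc1)OCC#C[C@H]2OC(=O)[C@@H](C)[C@]2(O[Si](CC)(CC)CC)[C@@H](OC(C)=O)[C@@H]3C(=C)C[C@H]4OC(C)(C)O[C@H]4[C@]3([C@@H](O)/C=C\I)C | intermediate
30 | seco tetraol: 2-, 8-, 13-, 14-OH, 9-OAc, 11(20)-ene, 16-OSiPh2tBu | CC(C)(C)[Si](c1ccccc1)(c1ccccc1)OCC#C[C@H]2OC(=O)[C@@H](C)[C@]2(O)[C@@H](OC(C)=O)[C@@H]3C(=C)C[C@@H](O)[C@@H](O)[C@]3([C@@H](O)/C=C\I)C | intermediate
31 | seco tetraacetate: 2-, 9-, 13-, 14-OAc, 8-OH | CC(C)(C)[Si](c1ccccc1)(c1ccccc1)OCC#C[C@H]2OC(=O)[C@@H](C)[C@]2(O)[C@@H](OC(C)=O)[C@@H]3C(=C)C[C@@H](OC(C)=O)[C@@H](OC(C)=O)[C@]3([C@@H](OC(C)=O)/C=C\I)C | intermediate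
32 | seco (11S)-11,20-epoxide | CC(C)(C)[Si](c1ccccc1)(c1ccccc1)OCC#C[C@H]2OC(=O)[C@@H](C)[C@]2(O)[C@@H](OC(C)=O)[C@@H]3[C@]4(CO4)C[C@@H](OC(C)=O)[C@@H](OC(C)=O)[C@]3([C@@H](OC(C)=O)/C=C\I)C | intermediate
33 | seco propargylic alcohol: 32 with free 16-OH | OCC#C[C@H]2OC(=O)[C@@H](C)[C@]2(O)[C@@H](OC(C)=O)[C@@H]3[C@]4(CO4)C[C@@H](OC(C)=O)[C@@H](OC(C)=O)[C@]3([C@@H](OC(C)=O)/C=C\I)C | intermediate
34 | seco alkenylstannane: Bu3Sn on C5, cis to C7 | OC/C([Sn](CCCC)(CCCC)CCCC)=C/[C@H]2OC(=O)[C@@H](C)[C@]2(O)[C@@H](OC(C)=O)[C@@H]3[C@]4(CO4)C[C@@H](OC(C)=O)[C@@H](OC(C)=O)[C@]3([C@@H](OC(C)=O)/C=C\I)C | intermediate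
35 | seco diiodide: (Z)-C3=C4–I and C5(I)=C6 with iodine cis to C7 | OC/C(I)=C/[C@H]2OC(=O)[C@@H](C)[C@]2(O)[C@@H](OC(C)=O)[C@@H]3[C@]4(CO4)C[C@@H](OC(C)=O)[C@@H](OC(C)=O)[C@]3([C@@H](OC(C)=O)/C=C\I)C | intermediate
36 | CNP0317528.3: (1R,2S,3Z,5E,7R,8R,9S,10R,11S,13R,14S,17S)-2,9,13,14-tetraacetoxy-11,20-epoxy-8,16-dihydroxybriara-3,5-diene 19,7-lactone | CC(=O)O[C@H]1/C=C\C(CO)=C/[C@H]2OC(=O)[C@@H](C)[C@]2(O)[C@@H](OC(C)=O)[C@@H]2[C@]3(CO3)C[C@@H](OC(C)=O)[C@@H](OC(C)=O)[C@@]12C | target

## Step count and risks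

Total: 25 steps. Longest linear sequence: 21 steps (steps 5–25, from dimethyl (R)-malate); the quinic acid branch is steps 1–4.

Steps most likely to fail:

Step 25 (the proposed new ring closure). Risks are oligomerisation, reductive loss of iodine, Z-to-E isomerisation at the alkenylnickel stage and reductive opening of the epoxide. The fallback uses known chemistry and sets out from 33. Step 24 is stopped before the iodine treatment and the alkenylstannane 34 is isolated (no new compound, F0). An intramolecular Stille coupling of its C5 stannane with its C4 iodide (Pd2(dba)3, AsPh3, DMF, high dilution, 40 °C) then gives the diene and comes back to the route at 36.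

Step 12 (three-component union). The new C9–C10 bond lies between two carbons that each flank a quaternary centre. The face of attack at C10 rests on a conformational argument. The aldolate 21 could also translactonise onto C19 before it is acetylated. The fallback sets out from 7. Conjugate addition of Me2CuLi in the presence of Me3SiCl gives the isolated silyl enol ether F1. A Mukaiyama aldol reaction of F1 with 19 (BF3·OEt2, CH2Cl2, −78 °C; open transition state, no basic alkoxide) gives the β-hydroxy ketone F2. Acetylation (Ac2O, DMAP, pyridine) comes back to the route at 22.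

Step 9 (one-pot reduction, alkynylation, lactonisation). Risks are over-reduction, slow collapse of the aluminium hemiacetal and incomplete chelation control at C7. The fallback sets out from 12. The lithium acetylide of 13 (BuLi, THF, −78 °C) adds to the dioxolanone carbonyl and, after loss of pivalaldehyde, gives the hydroxy ynone acid F3. Silylation (Et3SiOTf, 2,6-lutidine) gives the silyloxy ynone acid F4. Felkin–Anh reduction with Li(sBu)3BH (THF, −78 °C, silyloxy group anti to the hydride) and acidic work-up lactonise directly, coming back to the route at 17.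

## Further compounds

F0 | step 25 | none | none
F1 | step 12 | trimethylsilyl enol ether of the 3-methyl-3-(silylmethyl) ketone (C10=C11–OSiMe3) | C[Si](C)(C)OC1=C[C@](C)(C[Si](C)(C)OC(C)C)[C@@H]2OC(C)(C)O[C@@H]2C1
F2 | step 12 | seco β-hydroxy ketone: 22 with free 9-OH | CC(C)(C)[Si](c1ccccc1)(c1ccccc1)OCC#C[C@H]2OC(=O)[C@@H](C)[C@]2(O[Si](CC)(CC)CC)[C@@H](O)[C@@H]3C(=O)C[C@H]4OC(C)(C)O[C@H]4[C@]3(C[Si](C)(C)OC(C)C)C
F3 | step 9 | hydroxy ynone acid: 2-methyl-3-hydroxy-3-(phenylsulfanylmethyl)-4-oxo-7-(tert-butyldiphenylsilyloxy)hept-5-ynoic acid | CC(C)(C)[Si](c1ccccc1)(c1ccccc1)OCC#CC(=O)[C@@](O)(CSc1ccccc1)[C@H](C)C(O)=O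
F4 | step 9 | 3-O-triethylsilyl ether of F3 | CC(C)(C)[Si](c1ccccc1)(c1ccccc1)OCC#CC(=O)[C@@](O[Si](CC)(CC)CC)(CSc1ccccc1)[C@H](C)C(O)=O
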